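Retrosynthesis (labdane numbering): cut C12–C13 (Stille coupling of a butenolide stannane with an E-vinyl iodide), then C11=C12 (Takai olefination), then C9–C11 (carbonylation of a C9 enol triflate), and then undo ring A.
Enabling feature: in ring A the carbinol carbon C3 is bonded to the quaternary C4, which carries C18H3 and the oxidised C19. This array is the retron of a semipinacol shift. Moving C3 back from C4 to C19 makes C19 a member of a seven-membered ring C10–C1–C2–C3–C19–C4–C5 with a C4–C19 epoxide next to a C3 silyl ether.
That ring is cut at C19=C4 (ring-closing metathesis) and at C10–C1 and C10–C20 (two enolate alkylations). This leaves (S)-carvone: its ring is ring B, its carbonyl carbon is C9, its ring methyl is C17, and its isopropenyl group supplies C4 and C18.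
Forward order: ring B (carvone), seven-membered ring (metathesis), C3 oxygenation and directed epoxidation, remodelling of ring B (C11 ester, photodeconjugation to the C8=C17 methylene, vinyl iodide), contraction 7→6 to ring A, acetate, butenolide.
Stereochemistry: C5 comes from carvone. C10 is set by alkylation anti to the isopropenyl group and C3 by CBS reduction. C4 is relayed from C3 (syn-directed epoxidation, then inversion at C4 in the shift). C9 is set by protonation anti to the axial C20 methyl, and the E-alkene by Takai and Stille chemistry.

Key step: step 14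

Remark: labdane numbering and α/β descriptors (C20 methyl = α) are used for all intermediates; 5-iodopent-1-ene and 3-bromofuran-2(5H)-one are taken as purchasable.

Step 1
Reactants: 1 (S)-(+)-carvone
Product: 3 trans-6-methylcarvone, via lithium dienolate 2 (not isolated)
Conditions: LiN(i-Pr)2, THF, −78 °C; MeI, −78 to 0 °C
Reagents that add atoms: iodomethane CI
Why: Kinetic α'-deprotonation of the cross-conjugated enone followed by SN2 methylation (ketone enolate alkylation) is routine for carvone; the methyl group enters anti to the isopropenyl group, but this centre is flattened again in step 2, so its configuration is of no consequence.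

Step 2
Reactants: 3 trans-6-methylcarvone
Product: 5 6-methyl-6-(pent-4-enyl)carvone (chain trans to isopropenyl), via lithium dienolate 4 (not isolated)
Conditions: LiN(i-Pr)2, THF, −78 °C; 5-iodopent-1-ene, DMPU, −78 °C to rt
Reagents that add atoms: 5-iodopent-1-ene C=CCCCI
Why: A second ketone enolate alkylation: the fully substituted dienolate 4 can only react at C10 and takes up the primary iodide on the face opposite the neighbouring C5 isopropenyl group, which sets the quaternary C10 with the chain (C1) trans and the methyl group (C20) cis to C4, DMPU raising the reactivity of the lithium enolate towards the unactivated halide.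

Step 3
Reactants: 5 6-methyl-6-(pent-4-enyl)carvone
Product: 6 trans-fused 6-7 bicyclic dienone (C4=C19 alkene in the seven-membered ring)
Conditions: second-generation Grubbs catalyst RuCl2(=CHPh)(PCy3)(H2IMes) (cat.), CH2Cl2 (dilute), reflux
Reagents that add atoms: none
Why: Ring-closing metathesis: the ruthenium alkylidene loads on the monosubstituted chain alkene and closes on the 1,1-disubstituted isopropenyl group, the trans-diequatorial placing of the two arms favours the seven-membered ring, the electron-poor trisubstituted enone alkene is inert, and no stereocentre is formed.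

Step 4
Reactants: 6 trans-fused 6-7 bicyclic dienone
Product: 7 bicyclic bis-enone (C3 and C9 ketones)
Conditions: CrO3, 3,5-dimethylpyrazole, CH2Cl2, −20 °C
Reagents that add atoms: chromium trioxide O=[Cr](=O)=O
Why: Allylic oxidation with the CrO3–dimethylpyrazole complex: C3 is the only secondary allylic C–H position of the electron-rich C4=C19 alkene (C5 is a hindered methine, C18 a methyl group, and the enone alkene is deactivated), so the β-methyl cycloheptenone should form under non-basic conditions that leave the vinylogous C5–H untouched.

Step 5
Reactants: 7 bicyclic bis-enone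
Product: 8 (3R)-allylic alcohol (3α-OH)
Conditions: (S)-2-methyl-CBS-oxazaborolidine (cat.), catecholborane, toluene, −78 °C
Reagents that add atoms: none
Why: Corey–Bakshi–Shibata reduction: the C9 carbonyl, flanked by the quaternary C10 and the C8 methyl group, is too hindered to engage, and the (S)-oxazaborolidine, reading the alkenyl arm (C19) as the large group, delivers hydride to the β face of C3, the face that the axial C20 methyl group leaves open, which sets (3R), that is 3α-OH.

Step 6
Reactants: 8 (3R)-allylic alcohol
Product: 9 4α,19α-epoxy-3α-alcohol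
Conditions: VO(acac)2 (cat.), t-BuOOH, CH2Cl2, 0 °C
Reagents that add atoms: tert-butyl hydroperoxide CC(C)(C)OO
Why: Hydroxyl-directed epoxidation: the allylic alcohol binds the pentavalent vanadium alkylperoxide and oxygen is delivered to the alkene face syn to the 3α-OH, as is the rule for cyclohept-2-enols, which sets the α-epoxide (C4 and C19) against the steric bias of the ring system and leaves the enone untouched.

Step 7
Reactants: 9 4α,19α-epoxy-3α-alcohol
Product: 10 epoxy silyl ether enone
Conditions: TBSCl, imidazole, DMF, rt
Reagents that add atoms: tert-butyldimethylsilyl chloride CC(C)(C)[Si](C)(C)Cl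
Why: Standard silylation of the secondary alcohol; the silyl ether keeps this oxygen from binding the Lewis acid as an alkoxide in step 14, protects C3–O through steps 8 to 18 and later distinguishes the C3 oxygen from the C19 oxygen.

Step 8
Reactants: 10 epoxy silyl ether enone
Product: 12 C9 enol triflate, via lithium enolate 11 (not isolated)
Conditions: Li[HB(s-Bu)3], THF, −78 °C; N-(5-chloro-2-pyridyl)triflimide, −78 to 0 °C
Reagents that add atoms: N-(5-chloropyridin-2-yl)bis(trifluoromethanesulfonimide) Clc1ccc(nc1)N(S(=O)(=O)C(F)(F)F)S(=O)(=O)C(F)(F)F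
Why: Conjugate reduction with in situ enolate trapping: the bulky borohydride adds 1,4 at the unhindered C7 because the C9 carbonyl is shielded, and O-sulfonylation of the regiodefined tetrasubstituted enolate 11 fixes the C8=C9 double bond, the hindered epoxide and the silyl ether being inert at −78 °C.

Step 9
Reactants: 12 C9 enol triflate
Product: 13 conjugated C11 methyl ester (C8=C9)
Conditions: Pd(OAc)2 (cat.), dppp, CO (1 atm), Et3N, MeOH/DMF, 60 °C
Reagents that add atoms: carbon monoxide [C-]#[O+]; methanol CO
Why: Palladium-catalysed methoxycarbonylation of an enol triflate (oxidative addition to zerovalent palladium, CO insertion, methanolysis), a reaction that tolerates hindered tetrasubstituted cyclohexenyl triflates, installs C11 on C9.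

Step 10
Reactants: 13 conjugated C11 methyl ester
Product: 15 deconjugated methyl ester (C8=C17 methylene; 9β-H), via dienol 14 (not isolated)
Conditions: hν (254 nm, quartz), 1,2-dimethylimidazole (cat.), Et2O, rt
Reagents that add atoms: none
Why: Photochemical deconjugation of an α,β-unsaturated ester: the excited enoate undergoes a 1,5-hydrogen shift from the only γ-carbon that lies cis to the ester carbonyl, the C17 methyl group (C7 is trans), and the weak base ketonises dienol 14 by protonation of C9 from the β face, opposite the axial C20 methyl group, which gives the equatorial ester (9β-H) and the C8=C17 methylene in a product that no longer absorbs at 254 nm.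

Step 11
Reactants: 15 deconjugated methyl ester
Product: 16 C11 primary alcohol
Conditions: i-Bu2AlH, CH2Cl2, −78 °C
Reagents that add atoms: none
Why: Hydride reduction of the ester with i-Bu2AlH at low temperature, conditions under which a trisubstituted epoxide, a silyl ether and an isolated alkene are left alone.

Step 12
Reactants: 16 C11 primary alcohol
Product: 17 C11 aldehyde
Conditions: Dess–Martin periodinane, pyridine, CH2Cl2, 0 °C
Reagents that add atoms: none
Why: Dess–Martin oxidation under buffered conditions should give the β,γ-unsaturated aldehyde without epimerisation at C9 or migration of the C8=C17 double bond into conjugation.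

Step 13
Reactants: 17 C11 aldehyde
Product: 18 (E)-vinyl iodide with intact seven-membered epoxy silyl ether
Conditions: CrCl2, CHI3, THF, 0 °C to rt
Reagents that add atoms: iodoform IC(I)I
Why: Takai olefination: the geminal dichromium species from CHI3 and CrCl2 adds to the aldehyde and eliminates to the (E)-vinyl iodide under neutral conditions that spare the C9 stereocentre, the epoxide and the methylene group.

Step 14
Reactants: 18 (E)-vinyl iodide with intact seven-membered epoxy silyl ether
Product: 19 ring-contracted 3α-silyloxy C19 aldehyde (ring A formed)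
Conditions: MeAl(OAr)2 [Ar = 4-bromo-2,6-di-tert-butylphenyl; from AlMe3 and ArOH, CH2Cl2, rt], CH2Cl2, −78 °C
Reagents that add atoms: none
Why: The bulky, oxophilic aluminium phenoxide binds the epoxide oxygen, the C4–O bond at the tertiary carbon ionises, and the C19–C3 σ-bond swings from C19 to the rear of C4, so that C19 is expelled from the ring as the aluminium-bound aldehyde (semipinacol, Meinwald-type 1,2-shift). The closest known reaction types are the aluminium-phenoxide-promoted rearrangement of 2,3-epoxy alcohol silyl ethers bearing a trisubstituted epoxide to α-quaternary β-silyloxy aldehydes and the Lewis acid ring contraction of 1-methylcycloalkene oxides to 1-methylcycloalkanecarbaldehydes. Ring A is closed not by an exo or endo cyclisation but by this suprafacial 1,2-alkyl shift, which forms C3–C4 as C3–C19 breaks and turns the seven-membered ring into the chair six-membered ring of a trans-decalin. C4 is the only new stereocentre: the shift inverts C4, so the α-epoxide of step 6 brings C3 in from the β side and leaves C19 α (axial) and C18 β (equatorial), while C3 migrates with retention and keeps its 3α-oxygen. The step needs carbon migration to win over the C19 hydride shift (cycloheptanone), over proton loss to an allylic alcohol and over capture of the cation by oxygen or by the C8=C17 alkene. The rotation about C4–C19 that aligns C3 moves the 3α-silyloxy group away from the α-bound aluminium phenoxide whereas the rotation that aligns H19 drives them together, the 3α-oxygen cannot reach the rear of C4, the silyl ether rules out alkoxide formation and Payne isomerisation, release of medium-ring strain favours contraction, and the methylene group and vinyl iodide are too far from C4 to interfere.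

Step 15
Reactants: 19 ring-contracted 3α-silyloxy C19 aldehyde
Product: 20 C19 primary alcohol
Conditions: NaBH4, MeOH/THF, 0 °C
Reagents that add atoms: none
Why: Borohydride reduction of the neopentyl aldehyde, the only carbonyl group present.

Step 16
Reactants: 20 C19 primary alcohol
Product: 21 C19 acetate
Conditions: Ac2O, pyridine, DMAP (cat.), CH2Cl2, rt
Reagents that add atoms: acetic anhydride CC(=O)OC(C)=O
Why: DMAP-catalysed acetylation of the only free hydroxyl group, so that the C19 acetate and the C3 silyl ether are distinguished by the way the two oxygens emerged from step 14.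

Step 17
Reactants: 22 3-bromofuran-2(5H)-one
Product: 23 3-(tributylstannyl)furan-2(5H)-one
Conditions: (Bu3Sn)2, Pd(PPh3)4 (cat.), toluene, 100 °C
Reagents that add atoms: hexabutylditin CCCC[Sn](CCCC)(CCCC)[Sn](CCCC)(CCCC)CCCC
Why: Palladium-catalysed stannylation of an alkenyl bromide with a distannane (oxidative addition, tin–tin transmetalation, reductive elimination).

Step 18
Reactants: 21 C19 acetate, 23 3-(tributylstannyl)furan-2(5H)-one
Product: 24 3-O-TBS ether of the target
Conditions: Pd2(dba)3 (cat.), AsPh3, CuI (cat.), NMP, rt
Reagents that add atoms: none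
Why: Stille coupling of an (E)-alkenyl iodide with an alkenylstannane proceeds with retention of the double-bond geometry under neutral conditions, AsPh3 and CuI speeding up the transmetalation of the electron-poor stannane, and forms C12–C13.

Step 19
Reactants: 24 3-O-TBS ether of the target
Product: 25 target CNP0346413.1 (19-O-acetyl-14-deoxy-11,12-didehydroandrographolide)
Conditions: HF·pyridine, THF, 0 °C to rt
Reagents that add atoms: none
Why: Fluoride-mediated desilylation in acidic medium removes the hindered secondary silyl ether while avoiding base-induced 19→3 acetyl migration and isomerisation of the butenolide.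

Compound list
1 | (S)-(+)-carvone | CC1=CC[C@@H](CC1=O)C(C)=C | starting material
2 | lithium cross-conjugated dienolate of carvone (C9–O−, C9=C10) | CC1=CC[C@H](C(C)=C)C=C1[O-].[Li+] | intermediate
3 | trans-6-methylcarvone, methyl anti to isopropenyl (the minor 6-epimer is carried along) | CC1=CC[C@H](C(C)=C)[C@@H](C)C1=O | intermediate
4 | lithium dienolate of 6-methylcarvone | CC1=CC[C@H](C(C)=C)C(C)=C1[O-].[Li+] | intermediate
5 | 6-methyl-6-(pent-4-enyl)carvone; quaternary C10 with chain trans and methyl cis to the C5 isopropenyl group | CC1=CC[C@H](C(C)=C)[C@@](C)(CCCC=C)C1=O | intermediate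
6 | trans-fused bicyclo[5.4.0]undecadienone: ring B (C9=O, C7=C8, C17 methyl) fused at C5–C10 to the ring C10–C1–C2–C3–C19=C4(CH3)–C5; 5β-H, 10α-CH3 | CC1=CC[C@@H]2C(C)=CCCC[C@@]2(C)C1=O | intermediate
7 | bis-enone: compound 6 with C3 oxidised to the ketone (C3=O conjugated with C19=C4) | CC1=CC[C@@H]2C(C)=CC(=O)CC[C@@]2(C)C1=O | intermediate
8 | (3R)-allylic alcohol, 3α-OH, C19=C4 alkene, C9 enone retained | CC1=CC[C@@H]2C(C)=C[C@H](O)CC[C@@]2(C)C1=O | intermediate
9 | 4α,19α-epoxy-3α-alcohol (epoxide syn to OH), C9 enone retained | CC1=CC[C@@H]2[C@]3(C)O[C@@H]3[C@H](O)CC[C@@]2(C)C1=O | intermediate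
10 | 3α-O-TBS ether of 9 | CC1=CC[C@@H]2[C@]3(C)O[C@@H]3[C@H](O[Si](C)(C)C(C)(C)C)CC[C@@]2(C)C1=O | intermediate
11 | lithium enolate (C9–O−, C8=C9) from conjugate reduction of 10 | CC1=C([O-])[C@]2(C)CC[C@@H](O[Si](C)(C)C(C)(C)C)[C@H]3O[C@@]3(C)[C@H]2CC1.[Li+] | intermediate
12 | C9 enol triflate (C8=C9, C17 methyl on C8) | CC1=C(OS(=O)(=O)C(F)(F)F)[C@]2(C)CC[C@@H](O[Si](C)(C)C(C)(C)C)[C@H]3O[C@@]3(C)[C@H]2CC1 | intermediate
13 | conjugated methyl ester, C11O2Me on C9, C8=C9 | CC1=C(C(=O)OC)[C@]2(C)CC[C@@H](O[Si](C)(C)C(C)(C)C)[C@H]3O[C@@]3(C)[C@H]2CC1 | intermediate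
14 | dienol C17H2=C8–C9=C11(OH)OMe, OH cis to C8 | C=C1CC[C@@H]2[C@]3(C)O[C@@H]3[C@H](O[Si](C)(C)C(C)(C)C)CC[C@@]2(C)/C1=C(/O)OC | intermediate
15 | deconjugated methyl ester: C8=C17 methylene, 9β-H, equatorial 9α-CO2Me | C=C1CC[C@@H]2[C@]3(C)O[C@@H]3[C@H](O[Si](C)(C)C(C)(C)C)CC[C@@]2(C)[C@@H]1C(=O)OC | intermediate
16 | C11 primary alcohol (9α-CH2OH) | C=C1CC[C@@H]2[C@]3(C)O[C@@H]3[C@H](O[Si](C)(C)C(C)(C)C)CC[C@@]2(C)[C@@H]1CO | intermediate
17 | C11 aldehyde (9α-CHO) | C=C1CC[C@@H]2[C@]3(C)O[C@@H]3[C@H](O[Si](C)(C)C(C)(C)C)CC[C@@]2(C)[C@@H]1C=O | intermediate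
18 | (E)-C11=C12 vinyl iodide; seven-membered ring with 4α,19α-epoxide and 3α-OTBS | C=C1CC[C@@H]2[C@]3(C)O[C@@H]3[C@H](O[Si](C)(C)C(C)(C)C)CC[C@@]2(C)[C@@H]1/C=C/I | intermediate
19 | trans-decalin with ring A formed: C4 bearing 18-CH3 (β, equatorial) and 19-CHO (α, axial), 3α-OTBS, (E)-vinyl iodide | C=C1CC[C@@H]2[C@](C)(C=O)[C@H](O[Si](C)(C)C(C)(C)C)CC[C@@]2(C)[C@@H]1/C=C/I | intermediate
20 | C19 primary alcohol | C=C1CC[C@@H]2[C@](C)(CO)[C@H](O[Si](C)(C)C(C)(C)C)CC[C@@]2(C)[C@@H]1/C=C/I | intermediate
21 | C19 acetate, 3α-OTBS, (E)-vinyl iodide | C=C1CC[C@@H]2[C@](C)(COC(C)=O)[C@H](O[Si](C)(C)C(C)(C)C)CC[C@@]2(C)[C@@H]1/C=C/I | intermediate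
22 | 3-bromofuran-2(5H)-one | O=C1OCC=C1Br | starting material
23 | 3-(tributylstannyl)furan-2(5H)-one | CCCC[Sn](CCCC)(CCCC)C1=CCOC1=O | intermediate
24 | 3-O-TBS ether of the target | C=C1CC[C@@H]2[C@](C)(COC(C)=O)[C@H](O[Si](C)(C)C(C)(C)C)CC[C@@]2(C)[C@@H]1/C=C/C1=CCOC1=O | intermediate
25 | CNP0346413.1, 19-O-acetyl-14-deoxy-11,12-didehydroandrographolide | C=C1CC[C@@H]2[C@](C)(COC(C)=O)[C@H](O)CC[C@@]2(C)[C@@H]1/C=C/C1=CCOC1=O | target

Total step count: 19. Longest linear sequence: 18 (steps 1 to 16, 18 and 19; step 17 makes the coupling partner).

Steps most likely to fail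

Step 14. After ionisation of the epoxide, a hydride shift from C19 or loss of a proton may compete with the carbon shift.
- Route of the fallback: it sets out from 18 and comes back at 25.
- Change of approach: the migrating carbon becomes an acyl carbon. The acyl shift in α,β-epoxy ketones is a classical ring contraction (3-methyl-2,3-epoxycycloalkanone to 2-formyl-2-methylcycloalkanone).
- Contraction: desilylation of 18 (Bu4NF, THF) should give the epoxy alcohol F1. Dess–Martin oxidation should give the α,β-epoxy ketone F2. BF3·OEt2 (CH2Cl2, −78 to 0 °C) should give the ring-contracted β-keto aldehyde F3 by acyl shift with inversion at C4.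
- Oxygen differentiation: chemoselective reduction of the aldehyde (LiAlH(O-t-Bu)3, THF, −78 °C) should give the keto alcohol F4, and acetylation the keto acetate F5. NaBH4 (MeOH, 0 °C), with hydride entering from the β face opposite the axial C19 and C20 groups, should give the 3α-hydroxy acetate vinyl iodide F6.
- Return: F6 is coupled with 23 under the conditions of step 18 to give 25 directly.

Step 10. Photoenolisation may be slow, the ester may reconjugate during ketonisation, or protonation at C9 may show poor facial selectivity.
- Route of the fallback: it sets out from 10 and comes back at 16.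
- Methylene ketone: conjugate reduction of 10 as in step 8 and trapping of enolate 11 with PhSeBr should give the α-phenylselenyl ketone F7. Oxidation (H2O2, pyridine, CH2Cl2, 0 °C) and syn elimination of the selenoxide towards the C17 methyl group should give the exo-methylene ketone F8. Elimination towards C7 merely regenerates 10 for recycling.
- C11 and C9: Corey–Chaykovsky epoxidation (Me3S+ I−, n-BuLi, THF), with methylide attack on C9 from the open β face, should give the spiro alkenyl epoxide F9 with its C9–O bond α.
- Return: palladium-catalysed hydrogenolysis with formic acid (Pd2(dba)3, PBu3, HCO2H, Et3N, dioxane) should ionise this bond with zerovalent palladium entering anti, on the β face. Hydride should then pass to the more substituted allyl terminus C9 from the same face, giving 16 with 9β-H and the C8=C17 methylene.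

Step 2. Alkylation of the hindered, fully substituted enolate with an unactivated primary iodide may be sluggish, so that proton transfer and O-alkylation take over.
- Route of the fallback: it sets out from 3 and comes back at 7, and it also bypasses the allylic oxidation of step 4.
- Chain: enolate 4 is alkylated with allyl bromide, a far more reactive electrophile under the same facial control, to give 6-allyl-6-methylcarvone F10. Nitrite-modified aldehyde-selective Wacker oxidation (PdCl2(PhCN)2, CuCl2, AgNO2, O2, t-BuOH/MeNO2), which is at its best with allyl groups on quaternary carbon, should give the C3 aldehyde F11.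
- Ring: CH2=CHMgBr (THF, −78 °C) should add to the aldehyde in preference to the hindered enone and give the acyclic allylic alcohol F12 as both C3 epimers. Ring-closing metathesis as in step 3 should give the cycloheptenol F13.
- Return: Dess–Martin oxidation converges both epimers on 7.

Further compounds
F1 | step 14 | epoxy alcohol (18 without the silyl group) | C=C1CC[C@@H]2[C@]3(C)O[C@@H]3[C@H](O)CC[C@@]2(C)[C@@H]1/C=C/I
F2 | step 14 | α,β-epoxy ketone (C3=O, 4α,19α-epoxide) | C=C1CC[C@@H]2[C@]3(C)O[C@@H]3C(=O)CC[C@@]2(C)[C@@H]1/C=C/I
F3 | step 14 | ring-contracted β-keto aldehyde (C3=O, 19-CHO α) | C=C1CC[C@@H]2[C@](C)(C=O)C(=O)CC[C@@]2(C)[C@@H]1/C=C/I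
F4 | step 14 | keto alcohol (C3=O, 19-OH) | C=C1CC[C@@H]2[C@](C)(CO)C(=O)CC[C@@]2(C)[C@@H]1/C=C/I
F5 | step 14 | keto acetate (C3=O, 19-OAc) | C=C1CC[C@@H]2[C@](C)(COC(C)=O)C(=O)CC[C@@]2(C)[C@@H]1/C=C/I
F6 | step 14 | 3α-hydroxy acetate vinyl iodide | C=C1CC[C@@H]2[C@](C)(COC(C)=O)[C@H](O)CC[C@@]2(C)[C@@H]1/C=C/I
F7 | step 10 | α-phenylselenyl ketone (SePh and CH3 on C8, either C8 epimer) | CC1([Se]c2ccccc2)CC[C@@H]2[C@]3(C)O[C@@H]3[C@H](O[Si](C)(C)C(C)(C)C)CC[C@@]2(C)C1=O
F8 | step 10 | exo-methylene ketone (C9=O, C8=C17) | C=C1CC[C@@H]2[C@]3(C)O[C@@H]3[C@H](O[Si](C)(C)C(C)(C)C)CC[C@@]2(C)C1=O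
F9 | step 10 | spiro alkenyl epoxide at C9 (O α, C11 β) | C=C1CC[C@@H]2[C@]3(C)O[C@@H]3[C@H](O[Si](C)(C)C(C)(C)C)CC[C@@]2(C)[C@@]14CO4
F10 | step 2 | 6-allyl-6-methylcarvone (allyl trans to isopropenyl) | CC1=CC[C@H](C(C)=C)[C@@](C)(CC=C)C1=O
F11 | step 2 | C3 aldehyde | CC1=CC[C@H](C(C)=C)[C@@](C)(CCC=O)C1=O
F12 | step 2 | acyclic allylic alcohol (both C3 epimers) | CC1=CC[C@H](C(C)=C)[C@@](C)(CCC(O)C=C)C1=O
F13 | step 2 | cycloheptenol (both C3 epimers) | CC1=CC[C@@H]2C(C)=CC(O)CC[C@@]2(C)C1=O
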